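**Proposed synthesis of CNP0154747.0 (compound 19): ring B from a 2-pyrone and a silyl ynol ether**

## Analysis of the target

Compound 19 is a flavonol: a 4H-chromen-4-one (ring A fused to pyranone ring C; O1, C2, C3, C4, C4a, C5–C8, C8a) with a hydroxyl at C3 and aryl ring B (C1'–C6') on C2. Ring A carries OH at C7 and CH3 at C6 and has no oxygen at C5. Ring B is a catechol (OH at C3' and C4') with a 3-methylbut-2-enyl (prenyl) chain at C2', so C1', C2', C3' and C4' are four contiguous substituted carbons and only C5' and C6' bear hydrogen. There is no stereocentre, and the prenyl alkene ends in two methyl groups, so the task is purely one of regiochemistry and chemoselectivity. The prenyl alkene is the sensitive group: it does not tolerate electrophilic oxidants or hydrogenation, and under acid the neighbouring C3' hydroxyl can add to it to give a 2,2-dimethylchroman. The free catechol and the 3-hydroxy-enone are oxidisable in base, so they should be unmasked last. The hard part is the prenyl group at C2', wedged between the C1'–C2 bond and the C3' oxygen, because electrophilic prenylation of a 3,4-dioxygenated aryl carbonyl compound goes to C5' or C6'. The strategy rests on reading ring B as C1'(carbonyl carbon)–C2'(prenyl)–C3'(O)–C4'(O)–C5'H–C6'H. This is the sum of C6, C5, C4 and C3 of a 3-oxygenated 2-pyrone-6-carboxylate (C6 becomes C1', C3 becomes C4') and the two carbons of a prenyl-substituted ynol ether (C2' and C3').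

## Retrosynthetic reasoning

19 from 18. The last cut is at the three acetal O–CH2 bonds on the C7, C3' and C4' oxygens. Methoxymethyl acetals are chosen because every step between ring B formation and the end is basic, reductive or oxidative, and acetals pass all of them. One mild acid step then frees the three phenols; the C3 hydroxyl needs no protection.

18 from 16. Ring C is opened at O1–C2 and the C3–O bond is removed, leading back to 2'-hydroxychalcone 16. The forward reaction is an Algar–Flynn–Oyamada oxidative cyclisation, which closes the pyranone and installs the C3 hydroxyl in one basic operation that leaves acetals and the isolated alkene alone. Ring A has no substituent at C5, which is the structural condition for flavonol rather than aurone formation. A sequence of acyl transfer, acid-mediated ring closure and separate C3 metalation–oxidation was kept only as a fallback. It would put acid on the acetals before the end and a strong amide base beside the allylic benzylic CH2.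

16 from 12 and 15. The C2–C3 double bond of the enone is cut (aldol condensation). Aldehyde 12 has no α-hydrogen and ketone 15 has only one enolisable site, so the crossed condensation has one possible outcome.

15 from 14 from 13. The acetyl group is placed on 4-methylresorcinol 13 at the carbon ortho to one hydroxyl and para to the other, the only unhindered activated position. This sets the ring A pattern (C7 oxygen, C6 methyl). The hydroxyl not chelated to the ketone is then protected selectively.

12 from 11 from 10. The aldehyde is reached from ester 10 by reduction to alcohol 11 and benzylic oxidation. Two reliable steps are preferred to a single partial reduction of a hindered aryl ester.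

10 from 9 from 8. The silyl ether on the C3' oxygen in 8 is exchanged for a methoxymethyl acetal. An aryl silyl ether would be cleaved in an uncontrolled way by the hydroxide used in the condensation and the oxidative cyclisation. The exchange costs two steps and leaves a single, uniform deprotection at the end.

8 from 3 and 6 (through 7). Ring B is cut at C1'–C2' and C3'–C4'. Pyrone 3 supplies C1' with its ester, C6', C5' and C4' with its oxygen. Ynol ether 6 supplies C2' with the prenyl group and C3' with its oxygen. The cut is made here because it is the only one that delivers all four contiguous substituents, the hindered C2' prenyl included, in a single bond-forming event. The forward reaction is a regioselective inverse-demand cycloaddition followed by decarboxylative aromatisation of adduct 7.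

3 from 2 from 1, and 6 from 5 from 4. Pyrone 3 is the methyl ester and enol acetal of acid 1. Ynol ether 6 is the O-silylated ynolate 5, reached by one-carbon homologation of ester 4, whose prenyl unit is already in place. Both partners are thus one or two steps from purchasable materials, and the risk of the route sits in the cycloaddition.

## Alternatives that were turned down

Alternative 1: Ring C is cut at C4–C4a. The precursor is acid A1, a (Z)-3-aryloxyacrylic acid in which the ring A oxygen and ring B already sit on the future C2. Carboxyl activation (Lewis acid on the acid chloride, or a mixed anhydride) lets ring A attack through the carbon para to its silyloxy group and gives flavone A2.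
- For: it is convergent and the ring A regiochemistry is clear. The all-silyl protection allows a fluoride-only final step with no acid near the prenyl/phenol pair; on that point it is stronger than the chosen route, which ends with an acid step.
- Against: an acylium equivalent and a Lewis acid must coexist with the nucleophilic prenyl alkene held ortho to the reacting chain, and with three aryl silyl ethers. Only the Z acid can close.
- Against: A2 has hydrogen at C3. The hydroxyl would have to be added later by a strong amide base next to the ArCH2–allyl unit or by an electrophilic oxidant the alkene will not tolerate.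
- Against, and decisive: A1 presupposes ring B with its four contiguous substituents, which this disconnection does nothing to build.
- Comparison: the chosen strategy spends its key step on exactly that ring and brings the C3 oxygen in with ring C closure. Alternative 1 would add a separate ring B synthesis and a C3 oxidation, and would be longer.

Alternative 2: Ring B is cut at C1'–C2' and C1'–C6'. C1' is the 2-methyl carbon of chromone A3 and the other five ring B carbons come from pyranone A4. Double O-silylation with a silyl triflate and an amine makes A3 an exocyclic enol ether and A4 a pyrylium ion. The sequence is C–C bond formation at the unsubstituted pyranone C6, electrocyclic ring opening, base-induced aldol condensation onto the ketone bearing the prenyl CH2, aromatisation and fluoride work-up, giving A5.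
- For: it is the most convergent plan. The C3 oxygen is present from the start, so no oxidation of ring C is needed at all, and the C4' hydroxyl emerges differentiated. On convergence and on avoiding an oxidation it is stronger than the chosen route.
- Against: it is a cascade of four events without a close model for this substitution pattern. The ring-opened intermediate has a CH2 flanked by a ketone and the prenyl alkene; this is its most acidic site, and enolisation there moves the double bond into conjugation and destroys the prenyl group.
- Against: silyl triflates are reagents that cleave methoxymethyl acetals, three of which are present. A4 is itself a prenylated hydroxypyranone that needs several steps.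
- Comparison: the chosen key step is one pericyclic event driven by gas loss, and its partners 3 and 6 are two steps and one step from purchasable compounds.

Alternative 3: Ring C is cut at C3–C4. In dialdehyde A6 a triazolium-derived carbene turns the aromatic aldehyde (C4) into an acyl anion equivalent that adds to the tethered aliphatic aldehyde (C3) and gives 3-hydroxychromanone A7, which must then be dehydrogenated.
- For: the C3 oxygen arrives with ring closure under nearly neutral, metal-free conditions that neither acetals nor the prenyl group notice. This is milder than the alkaline peroxide of step 12, so it is stronger on that point.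
- Against: A6 contains an α-aryl-α-aryloxy acetaldehyde whose α-hydrogen is doubly activated, so enolisation and self-condensation compete. The aromatic aldehyde is deactivated by the para oxygen at C7, so the carbene may choose the wrong carbonyl.
- Against: making A6 requires a C–O bond between the ring A phenol and a hindered benzylic carbon next to the prenyl group, with two aldehydes kept apart by redox or protection steps. A7 still needs an oxidation, and ring B is again left to other chemistry.
- Comparison: the chosen route reaches the same oxidation level by a one-flask cyclisation–oxidation of 16 and solves ring B as well.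

Key step: step 4

## Route

Remark: 1, 4 and 13 are taken to be purchasable. The pyrone is numbered O1, C2 (carbonyl), C3–C6; ring B carbons carry primes.

Step 1
Reactants: 1 3-hydroxy-2-oxo-2H-pyran-6-carboxylic acid
Product: 2 methyl 3-hydroxy-2-oxo-2H-pyran-6-carboxylate
Conditions: MeOH, H2SO4 (cat.), reflux
Reagents that add atoms: methanol, CO
Why: Fischer esterification; the lactone and the enolic C3 hydroxyl do not react under acid catalysis, as in the preparation of other pyrone carboxylic esters.

Step 2
Reactants: 2 methyl 3-hydroxy-2-oxo-2H-pyran-6-carboxylate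
Product: 3 methyl 3-(methoxymethoxy)-2-oxo-2H-pyran-6-carboxylate
Conditions: MOMCl, i-Pr2NEt, CH2Cl2, 0 °C → rt
Reagents that add atoms: chloromethyl methyl ether, COCCl
Why: O-alkylation of the acidic enolic hydroxyl (Williamson-type acetal formation). Capping it removes the proton that would otherwise destroy the acid-sensitive ynol ether in step 4.

Step 3
Reactants: 4 ethyl 4-methylpent-3-enoate
Product: 6 triisopropyl[(5-methylhex-4-en-1-yn-1-yl)oxy]silane, via lithium ynolate 5 (not isolated)
Conditions: CH2Br2, lithium 2,2,6,6-tetramethylpiperidide, THF, −78 °C; LiN(SiMe3)2; n-BuLi, −78 → 0 °C; i-Pr3SiOTf, −78 → 0 °C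
Reagents that add atoms: dibromomethane, BrCBr; triisopropylsilyl trifluoromethanesulfonate, CC(C)[Si](OS(=O)(=O)C(F)(F)F)(C(C)C)C(C)C
Why: Kowalski ester homologation: LiCHBr2 adds to the ester, the dibromoketone enolate undergoes bromine–lithium exchange and a 1,2-shift of the prenyl CH2 group to give ynolate 5. The bulky silyl triflate then silylates oxygen rather than carbon, giving an isolable silyl ynol ether.

Step 4
Reactants: 3 methyl 3-(methoxymethoxy)-2-oxo-2H-pyran-6-carboxylate; 6 triisopropyl[(5-methylhex-4-en-1-yn-1-yl)oxy]silane
Product: 8 methyl 4-(methoxymethoxy)-2-(3-methylbut-2-en-1-yl)-3-[(triisopropylsilyl)oxy]benzoate, via bicyclic lactone 7 (not isolated)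
Conditions: PhMe, 110 °C, sealed tube
Reagents that add atoms: none
Why: Inverse-electron-demand Diels–Alder reaction followed by cycloreversion: the HOMO of silyl ynol ether 6, raised by the oxygen lone pair, meets the LUMO of pyrone 3, lowered by the lactone and the C6 ester. Bond formation should be asynchronous: the prenyl-bearing alkyne carbon (the nucleophilic β-carbon of the ynol ether) bonds first to pyrone C6, and the silyloxy-bearing carbon, which takes on ketenium character, then closes onto C3. The 2-oxabicyclo[2.2.2]octa-5,7-dien-3-one 7 should not survive, because retro-[4+2] loss of the O1–C2 bridge as CO2 is fast and irreversible at this temperature and leaves benzoate 8. The closest known reaction type is the arene synthesis from 2-pyrone carboxylates and ynamines or alkoxyalkynes; a silyl ynol ether is the less nucleophilic member of the same class, which is why heat is planned. Ring B is closed as a six-membered carbocycle by an intermolecular [4+2] cycloaddition that forms C1'–C2' and C3'–C4' in one operation; the two bridgehead stereocentres of 7 are racemic and vanish on aromatisation, so no stereocentre has to be controlled. The selectivity that matters is regiochemical: C6 is the δ-carbon of the lactone carbonyl, is bound to the ring oxygen and carries the ester, so it should be the most electrophilic diene terminus, whereas C3 carries the donor acetal oxygen; on the alkyne the silyloxy group fixes the nucleophilic carbon as the one bearing the prenyl CH2. Chemoselectivity within 6 follows from the same polarisation, since the isolated trisubstituted alkene is far less electron-rich than the ynol ether and is carried through as the prenyl group.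

Step 5
Reactants: 8 methyl 4-(methoxymethoxy)-2-(3-methylbut-2-en-1-yl)-3-[(triisopropylsilyl)oxy]benzoate
Product: 9 methyl 3-hydroxy-4-(methoxymethoxy)-2-(3-methylbut-2-en-1-yl)benzoate
Conditions: Bu4NF, THF, 0 °C
Reagents that add atoms: none
Why: Fluoride-induced cleavage of the aryl silyl ether, driven by the Si–F bond; ester, acetal and alkene are inert to fluoride at this temperature.

Step 6
Reactants: 9 methyl 3-hydroxy-4-(methoxymethoxy)-2-(3-methylbut-2-en-1-yl)benzoate
Product: 10 methyl 3,4-bis(methoxymethoxy)-2-(3-methylbut-2-en-1-yl)benzoate
Conditions: NaH, MOMCl, DMF, 0 °C → rt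
Reagents that add atoms: chloromethyl methyl ether, COCCl
Why: Williamson O-alkylation; the preformed sodium phenoxide in a dipolar solvent overcomes the hindrance from the flanking prenyl and acetal groups.

Step 7
Reactants: 10 methyl 3,4-bis(methoxymethoxy)-2-(3-methylbut-2-en-1-yl)benzoate
Product: 11 [3,4-bis(methoxymethoxy)-2-(3-methylbut-2-en-1-yl)phenyl]methanol
Conditions: i-Bu2AlH, CH2Cl2, −78 → 0 °C
Reagents that add atoms: none
Why: Hydride reduction of the aryl ester to the benzylic alcohol; acetals and the alkene are untouched.

Step 8
Reactants: 11 [3,4-bis(methoxymethoxy)-2-(3-methylbut-2-en-1-yl)phenyl]methanol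
Product: 12 3,4-bis(methoxymethoxy)-2-(3-methylbut-2-en-1-yl)benzaldehyde
Conditions: MnO2, CH2Cl2, rt
Reagents that add atoms: none
Why: Selective heterogeneous oxidation of an electron-rich benzylic alcohol; it stops at the aldehyde and does not attack the alkene.

Step 9
Reactants: 13 4-methylresorcinol (4-methylbenzene-1,3-diol)
Product: 14 1-(2,4-dihydroxy-5-methylphenyl)ethan-1-one
Conditions: AcOH, ZnCl2, 140 °C
Reagents that add atoms: acetic acid, CC(=O)O
Why: Nencki reaction (Friedel–Crafts C-acylation of a resorcinol). The acetyl group enters ortho to one hydroxyl and para to the other, because the position between the two hydroxyls is hindered and the remaining one is meta to both.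

Step 10
Reactants: 14 1-(2,4-dihydroxy-5-methylphenyl)ethan-1-one
Product: 15 1-[2-hydroxy-4-(methoxymethoxy)-5-methylphenyl]ethan-1-one
Conditions: MOMCl (1.1 equiv), K2CO3, acetone, rt
Reagents that add atoms: chloromethyl methyl ether, COCCl
Why: Selective Williamson O-alkylation; the C2 hydroxyl is held in a hydrogen bond to the ketone and is much less nucleophilic than the C4 hydroxyl.

Step 11
Reactants: 12 3,4-bis(methoxymethoxy)-2-(3-methylbut-2-en-1-yl)benzaldehyde; 15 1-[2-hydroxy-4-(methoxymethoxy)-5-methylphenyl]ethan-1-one
Product: 16 (2E)-3-[3,4-bis(methoxymethoxy)-2-(3-methylbut-2-en-1-yl)phenyl]-1-[2-hydroxy-4-(methoxymethoxy)-5-methylphenyl]prop-2-en-1-one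
Conditions: KOH, EtOH/H2O, rt
Reagents that add atoms: none
Why: Claisen–Schmidt condensation of a methyl ketone with a non-enolisable aldehyde. Elimination from the aldol by the E1cB path should give the E enone, the more stable isomer.

Step 12
Reactants: 16 (2E)-3-[3,4-bis(methoxymethoxy)-2-(3-methylbut-2-en-1-yl)phenyl]-1-[2-hydroxy-4-(methoxymethoxy)-5-methylphenyl]prop-2-en-1-one
Product: 18 3-hydroxy-7-(methoxymethoxy)-2-[3,4-bis(methoxymethoxy)-2-(3-methylbut-2-en-1-yl)phenyl]-6-methyl-4H-chromen-4-one, via dihydroflavonol 17 (not isolated)
Conditions: H2O2 (30% aq), NaOH, MeOH, 0 °C → rt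
Reagents that add atoms: hydrogen peroxide, OO
Why: Algar–Flynn–Oyamada reaction: the phenoxide closes ring C by 6-endo oxa-Michael addition, the resulting enolate is hydroxylated at C3 to 17, and 17 is oxidised further in the same flask to the flavonol, which erases both transient sp3 centres. The absence of a substituent at C5 of ring A favours flavonol over aurone. Nucleophilic peroxide does not epoxidise the isolated prenyl alkene.

Step 13
Reactants: 18 3-hydroxy-7-(methoxymethoxy)-2-[3,4-bis(methoxymethoxy)-2-(3-methylbut-2-en-1-yl)phenyl]-6-methyl-4H-chromen-4-one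
Product: 19 2-[3,4-dihydroxy-2-(3-methylbut-2-en-1-yl)phenyl]-3,7-dihydroxy-6-methyl-4H-chromen-4-one (CNP0154747.0)
Conditions: HCl (3 M aq)/MeOH, 40 °C
Reagents that add atoms: none
Why: Acid-catalysed acetal cleavage by transacetalisation to methanol removes all three methoxymethyl groups. Dilute acid and mild temperature are chosen so that the freed C3' hydroxyl does not add to the prenyl alkene.

## Compound list

1 | 3-hydroxy-2-oxo-2H-pyran-6-carboxylic acid | O=C(O)c1ccc(O)c(=O)o1 | starting material
2 | methyl 3-hydroxy-2-oxo-2H-pyran-6-carboxylate | COC(=O)c1ccc(O)c(=O)o1 | intermediate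
3 | methyl 3-(methoxymethoxy)-2-oxo-2H-pyran-6-carboxylate | COC(=O)c1ccc(OCOC)c(=O)o1 | intermediate
4 | ethyl 4-methylpent-3-enoate | CCOC(=O)CC=C(C)C | starting material
5 | lithium 5-methylhex-4-en-1-yn-1-olate | CC(C)=CCC#C[O-].[Li+] | intermediate (not isolated)
6 | triisopropyl[(5-methylhex-4-en-1-yn-1-yl)oxy]silane | CC(C)=CCC#CO[Si](C(C)C)(C(C)C)C(C)C | intermediate
7 | methyl 4-(methoxymethoxy)-7-(3-methylbut-2-en-1-yl)-3-oxo-8-[(triisopropylsilyl)oxy]-2-oxabicyclo[2.2.2]octa-5,7-diene-1-carboxylate (racemic) | COC(=O)C12OC(=O)C(OCOC)(C=C1)C(O[Si](C(C)C)(C(C)C)C(C)C)=C2CC=C(C)C | intermediate (not isolated)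
8 | methyl 4-(methoxymethoxy)-2-(3-methylbut-2-en-1-yl)-3-[(triisopropylsilyl)oxy]benzoate | COC(=O)c1ccc(OCOC)c(O[Si](C(C)C)(C(C)C)C(C)C)c1CC=C(C)C | intermediate
9 | methyl 3-hydroxy-4-(methoxymethoxy)-2-(3-methylbut-2-en-1-yl)benzoate | COC(=O)c1ccc(OCOC)c(O)c1CC=C(C)C | intermediate
10 | methyl 3,4-bis(methoxymethoxy)-2-(3-methylbut-2-en-1-yl)benzoate | COC(=O)c1ccc(OCOC)c(OCOC)c1CC=C(C)C | intermediate
11 | [3,4-bis(methoxymethoxy)-2-(3-methylbut-2-en-1-yl)phenyl]methanol | OCc1ccc(OCOC)c(OCOC)c1CC=C(C)C | intermediate
12 | 3,4-bis(methoxymethoxy)-2-(3-methylbut-2-en-1-yl)benzaldehyde | O=Cc1ccc(OCOC)c(OCOC)c1CC=C(C)C | intermediate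
13 | 4-methylresorcinol (4-methylbenzene-1,3-diol) | Cc1ccc(O)cc1O | starting material
14 | 1-(2,4-dihydroxy-5-methylphenyl)ethan-1-one | CC(=O)c1cc(C)c(O)cc1O | intermediate
15 | 1-[2-hydroxy-4-(methoxymethoxy)-5-methylphenyl]ethan-1-one | CC(=O)c1cc(C)c(OCOC)cc1O | intermediate
16 | (2E)-3-[3,4-bis(methoxymethoxy)-2-(3-methylbut-2-en-1-yl)phenyl]-1-[2-hydroxy-4-(methoxymethoxy)-5-methylphenyl]prop-2-en-1-one | O=C(/C=C/c1ccc(OCOC)c(OCOC)c1CC=C(C)C)c1cc(C)c(OCOC)cc1O | intermediate
17 | 3-hydroxy-7-(methoxymethoxy)-2-[3,4-bis(methoxymethoxy)-2-(3-methylbut-2-en-1-yl)phenyl]-6-methyl-2,3-dihydro-4H-chromen-4-one (racemic; configuration at C2 and C3 not controlled, both centres erased in the same flask) | O=C1c2cc(C)c(OCOC)cc2OC(c2ccc(OCOC)c(OCOC)c2CC=C(C)C)C1O | intermediate (not isolated)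
18 | 3-hydroxy-7-(methoxymethoxy)-2-[3,4-bis(methoxymethoxy)-2-(3-methylbut-2-en-1-yl)phenyl]-6-methyl-4H-chromen-4-one | CC(C)=CCc1c(-c2oc3cc(OCOC)c(C)cc3c(=O)c2O)ccc(OCOC)c1OCOC | intermediate
19 | 2-[3,4-dihydroxy-2-(3-methylbut-2-en-1-yl)phenyl]-3,7-dihydroxy-6-methyl-4H-chromen-4-one | CC(C)=CCc1c(-c2oc3cc(O)c(C)cc3c(=O)c2O)ccc(O)c1O | target

## Step count and risk

Total step count: 13.
Longest linear sequence: 10 steps (steps 1, 2, 4, 5, 6, 7, 8, 11, 12, 13).

Least certain steps:

**Step 4 (key step).** Three things may go wrong.
- Regiocontrol may erode. The donor oxygen at C3 and the ester at C6 form a push–pull pair that works against the intrinsic polarisation of the lactone, so some bonding of the nucleophilic alkyne carbon to C3 is conceivable.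
- The ynol ether may be consumed before it cycloadds, by [2+2] addition to the C5=C6 acrylate unit or by thermal silyl shift to a silylketene.
- The pyrone may simply be too electron-rich to react at a temperature the ynol ether tolerates.

Catalysis by AgNTf2, or an acyl group in place of the acetal on the pyrone oxygen, are adjustments within the same reaction. The fallback changes the approach: the ortho-prenyl group is installed by an aromatic Claisen rearrangement on a preformed catechol ester. This path uses neither 3 nor 6. It sets out from purchased methyl 3,4-dihydroxybenzoate F1 and comes back to the route at phenol 9. Selective alkylation of the more acidic C4 hydroxyl (MOMCl, one equivalent of K2CO3, acetone) should give methyl 3-hydroxy-4-(methoxymethoxy)benzoate F2. O-Alkylation with 3-chloro-3-methylbut-1-yne (DBU, CuCl2 cat., MeCN) should give methyl 4-(methoxymethoxy)-3-[(2-methylbut-3-yn-2-yl)oxy]benzoate F3. Semihydrogenation (H2, Pd/CaCO3 poisoned with Pb(OAc)2, quinoline) should give methyl 4-(methoxymethoxy)-3-[(2-methylbut-3-en-2-yl)oxy]benzoate F4. Heating in N,N-diethylaniline should then move the allyl unit by [3,3] shift to C2, the only free ortho carbon, with transposition of the allyl termini so that a prenyl group results, giving 9.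

**Step 3.** The α-hydrogens of 4 are both allylic and next to the ester. Deprotonation by the carbenoid or the amide base may therefore outrun addition to the carbonyl and return ester, possibly with the double bond moved into conjugation. Partial C-silylation of the ynolate is a lesser risk. The fallback sets out from ester 4 and comes back at ynolate 5 and hence at 6. Partial reduction with i-Bu2AlH at −78 °C gives 4-methylpent-3-enal F5. Olefination with CBr4 and PPh3 (Corey–Fuchs) gives 1,1-dibromo-5-methylhexa-1,4-diene F6. Two equivalents of n-BuLi give lithium 5-methylhex-4-en-1-yn-1-ide F7. Oxidation of the acetylide with LiOOt-Bu (from t-BuOOH and LiN(SiMe3)2) gives ynolate 5, which is silylated as in step 3.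

**Step 12.** The ortho-prenyl group twists ring B out of the enone plane. Ring closure may then stall at the flavanone or dihydroflavonol stage, or an epoxide pathway with five-membered closure to an aurone may compete. The fallback sets out from ester 10 (with ketone 15) and comes back at 18.
- LiOH in THF/MeOH/H2O gives 3,4-bis(methoxymethoxy)-2-(3-methylbut-2-en-1-yl)benzoic acid F8.
- EDC and DMAP with 15 give 2-acetyl-5-(methoxymethoxy)-4-methylphenyl 3,4-bis(methoxymethoxy)-2-(3-methylbut-2-en-1-yl)benzoate F9.
- KOt-Bu in THF (Baker–Venkataraman acyl shift) gives 1-[3,4-bis(methoxymethoxy)-2-(3-methylbut-2-en-1-yl)phenyl]-3-[2-hydroxy-4-(methoxymethoxy)-5-methylphenyl]propane-1,3-dione F10.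
- Cyclodehydration with pyridinium p-toluenesulfonate in toluene gives 7-(methoxymethoxy)-2-[3,4-bis(methoxymethoxy)-2-(3-methylbut-2-en-1-yl)phenyl]-6-methyl-4H-chromen-4-one F11.
- C3 lithiation with LiN(i-Pr)2 at −78 °C, B(OMe)3, then H2O2/NaHCO3 gives 18.

**Step 13.** Once the C3' hydroxyl is free, acid can add it across the neighbouring prenyl alkene (chroman formation) or hydrate the alkene. The fallback sets out from 18 and comes back at 19 without protic acid. Me3SiOTf and 2,2'-bipyridyl in CH2Cl2 at 0 °C exchange each aryl acetal for a silyl ether and silylate the C3 hydroxyl. This gives 2-[2-(3-methylbut-2-en-1-yl)-3,4-bis(trimethylsilyloxy)phenyl]-6-methyl-3,7-bis(trimethylsilyloxy)-4H-chromen-4-one F12, whose silyl ethers are hydrolysed on neutral aqueous methanol work-up.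

## Further compounds

F1 | step 4 | methyl 3,4-dihydroxybenzoate | COC(=O)c1ccc(O)c(O)c1
F2 | step 4 | methyl 3-hydroxy-4-(methoxymethoxy)benzoate | COC(=O)c1ccc(OCOC)c(O)c1
F3 | step 4 | methyl 4-(methoxymethoxy)-3-[(2-methylbut-3-yn-2-yl)oxy]benzoate | COC(=O)c1ccc(OCOC)c(OC(C)(C)C#C)c1
F4 | step 4 | methyl 4-(methoxymethoxy)-3-[(2-methylbut-3-en-2-yl)oxy]benzoate | COC(=O)c1ccc(OCOC)c(OC(C)(C)C=C)c1
F5 | step 3 | 4-methylpent-3-enal | CC(C)=CCC=O
F6 | step 3 | 1,1-dibromo-5-methylhexa-1,4-diene | CC(C)=CCC=C(Br)Br
F7 | step 3 | lithium 5-methylhex-4-en-1-yn-1-ide | CC(C)=CCC#[C-].[Li+]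
F8 | step 12 | 3,4-bis(methoxymethoxy)-2-(3-methylbut-2-en-1-yl)benzoic acid | OC(=O)c1ccc(OCOC)c(OCOC)c1CC=C(C)C
F9 | step 12 | 2-acetyl-5-(methoxymethoxy)-4-methylphenyl 3,4-bis(methoxymethoxy)-2-(3-methylbut-2-en-1-yl)benzoate | CC(=O)c1cc(C)c(OCOC)cc1OC(=O)c1ccc(OCOC)c(OCOC)c1CC=C(C)C
F10 | step 12 | 1-[3,4-bis(methoxymethoxy)-2-(3-methylbut-2-en-1-yl)phenyl]-3-[2-hydroxy-4-(methoxymethoxy)-5-methylphenyl]propane-1,3-dione | O=C(CC(=O)c1ccc(OCOC)c(OCOC)c1CC=C(C)C)c1cc(C)c(OCOC)cc1O
F11 | step 12 | 7-(methoxymethoxy)-2-[3,4-bis(methoxymethoxy)-2-(3-methylbut-2-en-1-yl)phenyl]-6-methyl-4H-chromen-4-one | CC(C)=CCc1c(-c2cc(=O)c3cc(C)c(OCOC)cc3o2)ccc(OCOC)c1OCOC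
F12 | step 13 | 2-[2-(3-methylbut-2-en-1-yl)-3,4-bis(trimethylsilyloxy)phenyl]-6-methyl-3,7-bis(trimethylsilyloxy)-4H-chromen-4-one | CC(C)=CCc1c(-c2oc3cc(O[Si](C)(C)C)c(C)cc3c(=O)c2O[Si](C)(C)C)ccc(O[Si](C)(C)C)c1O[Si](C)(C)C
A1 | alternative 1 | (2Z)-3-[3,4-bis(tert-butyldimethylsilyloxy)-2-(3-methylbut-2-en-1-yl)phenyl]-3-[3-(tert-butyldimethylsilyloxy)-4-methylphenoxy]prop-2-enoic acid | OC(=O)/C=C(\Oc1ccc(C)c(O[Si](C)(C)C(C)(C)C)c1)c1ccc(O[Si](C)(C)C(C)(C)C)c(O[Si](C)(C)C(C)(C)C)c1CC=C(C)C
A2 | alternative 1 | 7-(tert-butyldimethylsilyloxy)-2-[3,4-bis(tert-butyldimethylsilyloxy)-2-(3-methylbut-2-en-1-yl)phenyl]-6-methyl-4H-chromen-4-one | CC(C)=CCc1c(-c2cc(=O)c3cc(C)c(O[Si](C)(C)C(C)(C)C)cc3o2)ccc(O[Si](C)(C)C(C)(C)C)c1O[Si](C)(C)C(C)(C)C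
A3 | alternative 2 | 3,7-bis(methoxymethoxy)-2,6-dimethyl-4H-chromen-4-one | Cc1oc2cc(OCOC)c(C)cc2c(=O)c1OCOC
A4 | alternative 2 | 3-(methoxymethoxy)-2-(3-methylbut-2-en-1-yl)-4H-pyran-4-one | CC(C)=CCc1occc(=O)c1OCOC
A5 | alternative 2 | 2-[4-hydroxy-3-(methoxymethoxy)-2-(3-methylbut-2-en-1-yl)phenyl]-3,7-bis(methoxymethoxy)-6-methyl-4H-chromen-4-one | CC(C)=CCc1c(-c2oc3cc(OCOC)c(C)cc3c(=O)c2OCOC)ccc(O)c1OCOC
A6 | alternative 3 | 2-{1-[3,4-bis(methoxymethoxy)-2-(3-methylbut-2-en-1-yl)phenyl]-2-oxoethoxy}-4-(methoxymethoxy)-5-methylbenzaldehyde (racemic) | O=Cc1cc(C)c(OCOC)cc1OC(C=O)c1ccc(OCOC)c(OCOC)c1CC=C(C)C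
A7 | alternative 3 | 3-hydroxy-7-(methoxymethoxy)-2-[3,4-bis(methoxymethoxy)-2-(3-methylbut-2-en-1-yl)phenyl]-6-methyl-2,3-dihydro-4H-chromen-4-one (diastereomer mixture) | O=C1c2cc(C)c(OCOC)cc2OC(c2ccc(OCOC)c(OCOC)c2CC=C(C)C)C1O
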